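**Plan**

- Numbering: chain carbons C1 (lactone carbonyl) to C32 (the OCH2 carbon). The target is the unbranched 33-membered lactone of 32-hydroxydotriacontanoic acid (C32H62O2) and has no stereocentre.
- Retrosynthetic cuts, in order: C25–C26 (carried as a C25=C26 alkene, ring-closing metathesis), then the ester O–C1 bond, then C15–C16 of the acyl chain (sp3–sp3 coupling).
- This leads to three commercial pieces: oct-7-en-1-ol (C26–C32), 15-bromopentadecanoic acid (C1–C15) and 11-bromoundec-1-ene (C16–C25; its terminal carbon leaves as ethylene).
- Forward: the ester bond first, then the C15–C16 bond by copper-catalysed Grignard coupling, then the only ring (33-membered) by metathesis at C25=C26, then hydrogenation.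
- Enabling feature: the ring is strain-free and its only functional group is the O–C1(=O) ester. C25 and C26 are plain methylenes, twenty-three and six CH2 groups away from that ester, so each can be carried as the inner carbon of a terminal vinyl group and the two joined end to end.
- Stereochemistry: none to set; the E/Z mixture at C25=C26 is erased in the last step.

Key step: step 3

Remark: compounds 1, 2 and 4 are taken as commercial; compound 7 is expected as a mixture of alkene isomers.

**Step 1**
Reactants: 1 15-bromopentadecanoic acid; 2 oct-7-en-1-ol
Product: 3 oct-7-en-1-yl 15-bromopentadecanoate
Conditions: DCC (1.1 equiv), DMAP (0.1 equiv), CH2Cl2, 0 °C to rt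
Reagents that add atoms: none
Why: Steglich esterification, in which DCC activates the acid as the O-acylisourea and DMAP passes the acyl group to the primary alcohol at room temperature, conditions under which neither the primary bromide nor the terminal alkene should react.

**Step 2**
Reactants: 3 oct-7-en-1-yl 15-bromopentadecanoate; 4 11-bromoundec-1-ene
Product: 6 oct-7-en-1-yl hexacos-25-enoate, via undec-10-en-1-ylmagnesium bromide 5 (not isolated)
Conditions: 4, Mg turnings, THF, 45 °C; then added slowly to 3, Li2CuCl4 (3 mol %), NMP (4 equiv), THF, 0 °C to rt
Reagents that add atoms: none
Why: Copper-catalysed Kochi-type sp3–sp3 cross-coupling of a primary alkyl Grignard reagent with a primary alkyl bromide, which in THF/NMP should be much faster than addition of the Grignard reagent to the ester and leaves both terminal alkenes untouched.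

**Step 3**
Reactants: 6 oct-7-en-1-yl hexacos-25-enoate
Product: 7 (E/Z)-oxacyclotritriacont-26-en-2-one (dotriacont-25-en-32-olide)
Conditions: first-generation Grubbs catalyst RuCl2(=CHPh)(PCy3)2 (5 mol %), CH2Cl2, 1 mM, 40 °C, slow addition of 6, argon sparge
Reagents that add atoms: none
Why: Ring-closing olefin metathesis: the ruthenium benzylidene is exchanged for the alkylidene of one vinyl group, this adds across the other vinyl group to a ruthenacyclobutane, and cycloreversion releases the C25=C26 alkene and a ruthenium methylidene that carries the chain on with loss of ethylene. The closest known reaction type is the macrocyclic ring-closing metathesis of ω-alkenyl ω-alkenoates to large musk-type lactones. The one ring closed is the 33-membered oxacycle, joined end to end between the two inner vinyl carbons, and no smaller ring can form because no other alkene is present. No stereocentre arises, and the E/Z mixture at C25=C26 does not matter because step 4 removes it. The step needs ring closure to win over acyclic diene metathesis oligomerisation and needs both chain lengths to stay intact: millimolar concentration with slow addition and the reversibility of oligomerisation (back-biting to the strain-free ring as ethylene is swept out) should secure the first, and the first-generation catalyst at 40 °C, which migrates terminal double bonds very little, should secure the second. The substrate helps in that the ester sits six and twenty-three methylenes away from the two alkenes, too far to tie up the ruthenium alkylidene in a five- or six-membered chelate.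

**Step 4**
Reactants: 7 (E/Z)-oxacyclotritriacont-26-en-2-one
Product: 8 oxacyclotritriacontan-2-one (dotriacontan-32-olide)
Conditions: H2 (1 atm), 10 wt % Pd/C, EtOAc, rt
Reagents that add atoms: none
Why: Heterogeneous catalytic hydrogenation of an unhindered disubstituted alkene, in which both alkene isomers converge on the same saturated ring and the lactone should not be hydrogenolysed.

**Compound list**

1 | 15-bromopentadecanoic acid | OC(=O)CCCCCCCCCCCCCCBr | starting material
2 | oct-7-en-1-ol | OCCCCCCC=C | starting material
3 | oct-7-en-1-yl 15-bromopentadecanoate | C=CCCCCCCOC(=O)CCCCCCCCCCCCCCBr | intermediate
4 | 11-bromoundec-1-ene | C=CCCCCCCCCCBr | starting material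
5 | undec-10-en-1-ylmagnesium bromide | C=CCCCCCCCCC[Mg]Br | intermediate
6 | oct-7-en-1-yl hexacos-25-enoate | C=CCCCCCCOC(=O)CCCCCCCCCCCCCCCCCCCCCCCC=C | intermediate
7 | (E/Z)-oxacyclotritriacont-26-en-2-one (dotriacont-25-en-32-olide, mixture of alkene isomers) | O=C1CCCCCCCCCCCCCCCCCCCCCCCC=CCCCCCCO1 | intermediate
8 | oxacyclotritriacontan-2-one (dotriacontan-32-olide) | O=C1CCCCCCCCCCCCCCCCCCCCCCCCCCCCCCCO1 | target

**Totals**

Total step count: 4
Longest linear sequence: 4 steps (1 → 3 → 6 → 7 → 8)

**Steps most likely to fail**

Step 3. Intermolecular metathesis to oligomers may outrun ring closure, or a terminal double bond may migrate before closure so that a shorter ring forms with loss of propene. The fallback sets out from 6 and comes back at 7. Ozonolysis of both vinyl groups of 6 (O3, CH2Cl2, −78 °C; then PPh3) should give the dialdehyde 7-oxoheptyl 25-oxopentacosanoate F1, whose two formyl carbons are C26 and C25. Intramolecular McMurry coupling of F1 on low-valent titanium (TiCl3(DME)1.5, Zn–Cu couple, DME, reflux, syringe-pump addition) should then join C25 to C26 as the alkene and give 7. Aldehyde–aldehyde coupling is expected to be far faster than attack on the isolated ester, and the closure is templated on the titanium surface and independent of metathesis equilibria.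

Step 2. The Grignard reagent may add to the ester carbonyl, or the bromide may be reduced or eliminated in place of substitution. The fallback sets out from 1 and 5 and comes back at 6, with the order of ester formation and chain extension exchanged. Acid 1 would be treated with 5 (2.3 equiv) and Li2CuCl4 (3 mol %) in THF at −20 °C. The first equivalent should deprotonate the acid to bromomagnesium 15-bromopentadecanoate F2, whose carboxylate is inert to Grignard addition. The second should couple at the C–Br bond and give, after acidic work-up, hexacos-25-enoic acid F3. DCC/DMAP esterification of F3 with 2 should then give 6.

Step 4. The hydrogenation may stall through poisoning of the palladium surface by ruthenium and phosphine residues carried over, or through poor solubility of the waxy lactone. The fallback sets out from 7 and comes back at 8. Metal-free reduction with diimide generated in the flask (p-toluenesulfonyl hydrazide, NaOAc, DME/H2O, reflux) should saturate the unhindered alkene by concerted syn transfer of two hydrogens without touching the lactone. This fallback makes no new compound (F0).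

**Further compounds**

F1 | step 3 | 7-oxoheptyl 25-oxopentacosanoate | O=CCCCCCCOC(=O)CCCCCCCCCCCCCCCCCCCCCCCC=O
F2 | step 2 | bromomagnesium 15-bromopentadecanoate | BrCCCCCCCCCCCCCCC(=O)O[Mg]Br
F3 | step 2 | hexacos-25-enoic acid | C=CCCCCCCCCCCCCCCCCCCCCCCCC(=O)O
F0 | step 4 | none | none
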